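## Retrosynthetic overview

1. The dialdehyde comes from a double Swern oxidation of the 11,12-diol. The 5α-OH comes from reductive γ-C–O cleavage of the 5α,6α-epoxide of a drima-5,7-dien-12-al. The 12-CHO comes from allylic oxidation of CH3-12.
2. The drima-5,7-diene core comes from one proton-initiated, head-to-tail cationic bicyclisation of an open-chain 5,6-didehydrofarnesyl (allenic) diester. Ring A (C4–C5) closes first, ring B (C9–C10) second, and loss of H-7 ends the cascade as in drimenol formation.
3. The allene is the central π-nucleophile. It turns the C10 cation into an allyl cation, keeps C5 sp2 as the handle for the 5-OH, and lets the pre-installed 1-acyloxy stereocentre steer C10 and C9.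
4. The allenic ester comes from esterification and CBS reduction of an allenyl ketone. That ketone comes from a ketene (C8 acid from geranyl acetate) and an acyl ylide (C7, from methallyl chloride).

Assumption: drimane numbering (C1–C15) is used for cyclised and open-chain carbons alike, and 3-(triphenylphosphoranylidene)butan-2-one and (E)-4-acetoxycinnamic acid are taken as catalogue chemicals.

## Route

Step 1
Reactants: 1 geranyl acetate
Product: 3 (4E)-6-acetoxy-4-methylhex-4-enoic acid, via acetoxy aldehyde 2 (not isolated)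
Conditions: O3 (1.0 equiv), acetone–H2O 95:5, 0 °C; then NaClO2, NaH2PO4, 0 °C → rt
Reagents that add atoms: ozone [O-][O+]=O; sodium chlorite [Na+].[O-]Cl=O
Why: Chemoselective ozonolysis followed by Pinnick oxidation, in which the electron-rich 6,7-alkene reacts much faster than the 2,3-alkene deactivated by the allylic acetate, water turns the carbonyl oxide directly into aldehyde 2 plus H2O2 (which then scavenges HOCl), no stereocentre is formed and the E-alkene (later C8=C9) is untouched.

Step 2
Reactants: 4 3-(triphenyl-λ5-phosphanylidene)butan-2-one; 5 3-chloro-2-methylprop-1-ene (methallyl chloride)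
Product: 7 6-methyl-2-(triphenyl-λ5-phosphanylidene)hept-6-en-3-one, via ylide anion 6 (not isolated)
Conditions: n-BuLi (1.05 equiv), THF, −78 °C; then 5, −78 °C → rt
Reagents that add atoms: none
Why: Ylide-anion alkylation, in which n-BuLi removes an acetyl CH3 proton of the stabilised ylide and anion 6 is alkylated at that terminal carbon by the allylic chloride (SN2) while the P=C unit survives, with no stereocentre involved.

Step 3
Reactants: 3 (4E)-6-acetoxy-4-methylhex-4-enoic acid; 7 6-methyl-2-(triphenyl-λ5-phosphanylidene)hept-6-en-3-one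
Product: 10 (2E)-3,7,11-trimethyl-8-oxododeca-2,5,6,11-tetraen-1-yl acetate, via acid chloride 8 (not isolated), via ketene 9 (not isolated)
Conditions: (COCl)2, cat DMF, CH2Cl2, 0 °C → rt, evaporate; add slowly to 7, Et3N (1.1 equiv), CH2Cl2, 0 °C
Reagents that add atoms: none
Why: Ketene Wittig allenation, in which Et3N dehydrochlorinates 8 to the monosubstituted ketene 9 and the stabilised ylide traps it to give the trisubstituted allenyl ketone, the allene axis being formed racemic, which does no harm because it is erased in step 6.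

Step 4
Reactants: 10 (2E)-3,7,11-trimethyl-8-oxododeca-2,5,6,11-tetraen-1-yl acetate
Product: 11 (2E,8R)-8-hydroxy-3,7,11-trimethyldodeca-2,5,6,11-tetraen-1-yl acetate
Conditions: (S)-Me-CBS (20 mol %), catecholborane (1.8 equiv), toluene, −78 °C
Reagents that add atoms: none
Why: Corey–Bakshi–Shibata reduction, in which the branched sp2 1-methylallenyl group acts as the large substituent and the CH2CH2 chain as the small one, so the (S)-catalyst gives the R carbinol (C1 of the target), and catecholborane at −78 °C leaves alkenes, allene and acetate alone.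

Step 5
Reactants: 11 (2E,8R)-8-hydroxy-3,7,11-trimethyldodeca-2,5,6,11-tetraen-1-yl acetate; 12 (E)-4-acetoxycinnamic acid
Product: 13 (2E,8R)-8-[(E)-4-acetoxycinnamoyloxy]-3,7,11-trimethyldodeca-2,5,6,11-tetraen-1-yl acetate
Conditions: DCC, DMAP (10 mol %), CH2Cl2, 0 °C → rt
Reagents that add atoms: none
Why: Steglich esterification at the stage where the C1 alcohol is still an unhindered open-chain carbinol, proceeding at the acyl carbon so that the C1 configuration is retained, with the phenol masked as its acetate.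

Step 6
Reactants: 13 (2E,8R)-8-[(E)-4-acetoxycinnamoyloxy]-3,7,11-trimethyldodeca-2,5,6,11-tetraen-1-yl acetate
Product: 16 1β-[(E)-4-acetoxycinnamoyloxy]drima-5,7-dien-11-yl acetate, via ring-A allyl cation 14 (not isolated), via C8 drimenyl cation 15 (not isolated)
Conditions: Tf2NH (20 mol %), CH2Cl2–2-nitropropane 1:1, −78 → −45 °C; Et3N quench
Reagents that add atoms: none
Why: Proposed new method: Markovnikov protonation of the most basic alkene (1,1-disubstituted, not flanked by oxygen) gives the C4 tertiary cation, which the central allene carbon C5 captures 6-endo from the H-6 side to give allyl cation 14 (both allene epimers converge because the axis becomes planar); the pseudo-axial 1-acyloxy group (A1,2 strain against CH3-10, anchimeric shielding as in 1,2-trans glycosylation) blocks the β-face, so the E-C8=C9 alkene adds to C10 from the α-face through a half-chair that places CH3-10 β and CH2OAc-9 β, and cation 15 loses H-7 to the conjugated diene and returns the proton; the closest known reaction types are the proton-initiated farnesyl acetate to drimenyl acetate bicyclisation, allyl-cation-initiated polyene cyclisations of the Johnson type and the neryl to α-terpinyl closure.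

Step 7
Reactants: 16 1β-[(E)-4-acetoxycinnamoyloxy]drima-5,7-dien-11-yl acetate
Product: 17 1β-[(E)-4-acetoxycinnamoyloxy]-12-oxodrima-5,7-dien-11-yl acetate
Conditions: SeO2 (1.3 equiv), 1,4-dioxane (1 % H2O), 75 °C
Reagents that add atoms: selenium dioxide O=[Se]=O
Why: Riley allylic oxidation (ene reaction, [2,3]-shift, then further oxidation to the aldehyde), in which CH3-12 is the only allylic CH3 or CH2 group of the diene, the tertiary C9–H ranks lower, both diene termini are fully substituted (which disfavours cycloaddition of SeO2), and no stereocentre is touched.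

Step 8
Reactants: 17 1β-[(E)-4-acetoxycinnamoyloxy]-12-oxodrima-5,7-dien-11-yl acetate
Product: 18 1β-[(E)-4-acetoxycinnamoyloxy]-5α,6α-epoxy-12-oxodrim-7-en-11-yl acetate
Conditions: mCPBA (1.2 equiv), NaHCO3, CH2Cl2, 0 °C
Reagents that add atoms: meta-chloroperoxybenzoic acid OOC(=O)c1cccc(Cl)c1
Why: Prilezhaev epoxidation of the distal γ,δ-alkene of the dienal, which is the most electron-rich C=C (the enal and cinnamate alkenes are deactivated), with attack from the α-face opposite the axial 10β- and 4β-methyl groups as for steroidal 4,6-dien-3-ones, which sets C5–O as α.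

Step 9
Reactants: 18 1β-[(E)-4-acetoxycinnamoyloxy]-5α,6α-epoxy-12-oxodrim-7-en-11-yl acetate
Product: 20 1β-[(E)-4-acetoxycinnamoyloxy]-5α-hydroxy-12-oxodrim-7-en-11-yl acetate, via deconjugated aldehyde 19 (not isolated)
Conditions: SmI2 (2.5 equiv), THF–MeOH 10:1, −78 °C, 10 min; aqueous work-up; Et3N (20 mol %), CH2Cl2, rt
Reagents that add atoms: none
Why: SmI2 reduction of a γ,δ-epoxy-α,β-unsaturated carbonyl compound, in which two-electron transfer into the enal π-system expels the vinylogous α (C6–O) bond while the C5–O bond and its α configuration stay intact, kinetic α-protonation gives 19 and mild base returns the alkene into conjugation, and the electron transfer needs no approach to the hindered β-face.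

Step 10
Reactants: 20 1β-[(E)-4-acetoxycinnamoyloxy]-5α-hydroxy-12-oxodrim-7-en-11-yl acetate
Product: 22 1β-[(E)-p-coumaroyloxy]drim-7-ene-5α,11,12-triol, via allylic alcohol 21 (not isolated)
Conditions: NaBH4, CeCl3·7H2O, MeOH, −20 °C; then K2CO3 (0.3 equiv), 0 °C; NH4Cl work-up
Reagents that add atoms: none
Why: Luche 1,2-reduction of the enal followed in the same flask by Zemplén-type transesterification, which removes the aryl acetate and the primary acetate much faster than the conjugated ester of the hindered secondary C1 oxygen, and which avoids a free 11-hydroxy-12-aldehyde that would close to a lactol.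

Step 11
Reactants: 22 1β-[(E)-p-coumaroyloxy]drim-7-ene-5α,11,12-triol
Product: 24 1β-[(E)-p-coumaroyloxy]-5α-hydroxypolygodial, via tris-TMS ether 23 (not isolated)
Conditions: TMSCl (3.3 equiv), imidazole, CH2Cl2, 0 °C, filter, concentrate; (COCl)2, DMSO, CH2Cl2, −78 → −35 °C; Et3N, −78 → 0 °C; pH 5 buffer
Reagents that add atoms: none
Why: Swern oxidation run directly on the primary trimethylsilyl ethers, so that both primary oxygens become alkoxysulfonium ions before base is added (no lactol and hence no lactone), the phenol stays masked as its aryl silyl ether until the mildly acidic work-up, the tertiary 5-OH cannot be oxidised, and Et3N at or below 0 °C leaves the 9β-CHO unepimerised as in polygodial syntheses.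

## Compound list

1 | geranyl acetate | CC(C)=CCC/C(C)=C/COC(C)=O | starting material
2 | (2E)-3-methyl-6-oxohex-2-en-1-yl acetate | O=CCC/C(C)=C/COC(C)=O | intermediate
3 | (4E)-6-acetoxy-4-methylhex-4-enoic acid | OC(=O)CC/C(C)=C/COC(C)=O | intermediate
4 | 3-(triphenyl-λ5-phosphanylidene)butan-2-one | CC(=O)C(C)=P(c1ccccc1)(c1ccccc1)c1ccccc1 | starting material
5 | 3-chloro-2-methylprop-1-ene | CC(=C)CCl | starting material
6 | lithium salt of the ylide anion of 4 (deprotonated at the acetyl CH3) | [Li+].[CH2-]C(=O)C(C)=P(c1ccccc1)(c1ccccc1)c1ccccc1 | intermediate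
7 | 6-methyl-2-(triphenyl-λ5-phosphanylidene)hept-6-en-3-one | CC(=C)CCC(=O)C(C)=P(c1ccccc1)(c1ccccc1)c1ccccc1 | intermediate
8 | (4E)-6-acetoxy-4-methylhex-4-enoyl chloride | ClC(=O)CC/C(C)=C/COC(C)=O | intermediate
9 | (4E)-6-acetoxy-4-methylhexa-1,4-dien-1-one (ketene) | O=C=CC/C(C)=C/COC(C)=O | intermediate
10 | (2E)-3,7,11-trimethyl-8-oxododeca-2,5,6,11-tetraen-1-yl acetate (allene axis racemic) | CC(=C)CCC(=O)C(C)=C=CC/C(C)=C/COC(C)=O | intermediate
11 | (2E,8R)-8-hydroxy-3,7,11-trimethyldodeca-2,5,6,11-tetraen-1-yl acetate (both allene-axis epimers) | CC(=C)CC[C@@H](O)C(C)=C=CC/C(C)=C/COC(C)=O | intermediate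
12 | (E)-4-acetoxycinnamic acid | CC(=O)Oc1ccc(/C=C/C(O)=O)cc1 | starting material
13 | (2E,8R)-8-[(E)-4-acetoxycinnamoyloxy]-3,7,11-trimethyldodeca-2,5,6,11-tetraen-1-yl acetate (both allene-axis epimers) | CC(=C)CC[C@@H](OC(=O)/C=C/c1ccc(OC(C)=O)cc1)C(C)=C=CC/C(C)=C/COC(C)=O | intermediate
14 | ring-A allyl cation (C10/C6 termini, C7 cis to C10, 1R ester) | CC1(C)CC[C@@H](OC(=O)/C=C/c2ccc(OC(C)=O)cc2)[C+](C)/C1=C\C/C(C)=C/COC(C)=O | intermediate
15 | bicyclic C8 cation (1β-O, 9α-H, 10β-CH3, Δ5) | CC1(C)CC[C@@H](OC(=O)/C=C/c2ccc(OC(C)=O)cc2)[C@]2(C)[C@@H](COC(C)=O)[C+](C)CC=C12 | intermediate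
16 | 1β-[(E)-4-acetoxycinnamoyloxy]drima-5,7-dien-11-yl acetate (9α-H, 10β-CH3) | CC1(C)CC[C@@H](OC(=O)/C=C/c2ccc(OC(C)=O)cc2)[C@]2(C)[C@@H](COC(C)=O)C(C)=CC=C12 | intermediate
17 | 1β-[(E)-4-acetoxycinnamoyloxy]-12-oxodrima-5,7-dien-11-yl acetate | CC1(C)CC[C@@H](OC(=O)/C=C/c2ccc(OC(C)=O)cc2)[C@]2(C)[C@@H](COC(C)=O)C(C=O)=CC=C12 | intermediate
18 | 1β-[(E)-4-acetoxycinnamoyloxy]-5α,6α-epoxy-12-oxodrim-7-en-11-yl acetate | CC1(C)CC[C@@H](OC(=O)/C=C/c2ccc(OC(C)=O)cc2)[C@]2(C)[C@@H](COC(C)=O)C(C=O)=C[C@@H]3O[C@]123 | intermediate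
19 | 1β-[(E)-4-acetoxycinnamoyloxy]-5α-hydroxy-12-oxodrim-6-en-11-yl acetate (C8 epimers) | CC1(C)CC[C@@H](OC(=O)/C=C/c2ccc(OC(C)=O)cc2)[C@]2(C)[C@@H](COC(C)=O)C(C=O)C=C[C@@]12O | intermediate
20 | 1β-[(E)-4-acetoxycinnamoyloxy]-5α-hydroxy-12-oxodrim-7-en-11-yl acetate | CC1(C)CC[C@@H](OC(=O)/C=C/c2ccc(OC(C)=O)cc2)[C@]2(C)[C@@H](COC(C)=O)C(C=O)=CC[C@@]12O | intermediate
21 | 1β-[(E)-4-acetoxycinnamoyloxy]-5α,12-dihydroxydrim-7-en-11-yl acetate | CC1(C)CC[C@@H](OC(=O)/C=C/c2ccc(OC(C)=O)cc2)[C@]2(C)[C@@H](COC(C)=O)C(CO)=CC[C@@]12O | intermediate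
22 | 1β-[(E)-p-coumaroyloxy]drim-7-ene-5α,11,12-triol | CC1(C)CC[C@@H](OC(=O)/C=C/c2ccc(O)cc2)[C@]2(C)[C@@H](CO)C(CO)=CC[C@@]12O | intermediate
23 | 11,12,4'-tris-O-trimethylsilyl ether of 22 (5α-OH free) | CC1(C)CC[C@@H](OC(=O)/C=C/c2ccc(O[Si](C)(C)C)cc2)[C@]2(C)[C@@H](CO[Si](C)(C)C)C(CO[Si](C)(C)C)=CC[C@@]12O | intermediate
24 | 1β-[(E)-p-coumaroyloxy]-5α-hydroxypolygodial (1R,5R,9R,10S in drimane numbering) | CC1(C)CC[C@@H](OC(=O)/C=C/c2ccc(O)cc2)[C@]2(C)[C@@H](C=O)C(C=O)=CC[C@@]12O | target

## Step count and risks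

Total steps: 11. Longest linear sequence: 10 (steps 1 and 3–11; step 2 runs in parallel).

**Step 6 (allene-relayed bicyclisation).**
- Ways it can fail:
  - The allene or the C1 ester may be attacked by acid before the isopropenyl group.
  - Cation 14 may only lose a proton to trienes.
  - The facial or half-chair preference may be weak.
- Fallback: it sets out from 2 (isolated by leaving out the chlorite stage of step 1) and 7, and comes back at 17.
  - Wittig olefination in warm toluene gives (2E,6E)-3,7,11-trimethyl-8-oxododeca-2,6,11-trien-1-yl acetate F1.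
  - (S)-Me-CBS and catecholborane give (2E,6E,8R)-8-hydroxy-3,7,11-trimethyldodeca-2,6,11-trien-1-yl acetate F2.
  - Steglich esterification with 12 gives (2E,6E,8R)-8-[(E)-4-acetoxycinnamoyloxy]-3,7,11-trimethyldodeca-2,6,11-trien-1-yl acetate F3.
  - Proton-initiated chair–chair bicyclisation of this ordinary triene, with the ester equatorial, gives 1β-[(E)-4-acetoxycinnamoyloxy]drim-7-en-11-yl acetate F4.
  - SeO2 oxidation of CH3-12 gives 1β-[(E)-4-acetoxycinnamoyloxy]-12-oxodrim-7-en-11-yl acetate F5.
  - Chloranil γ,δ-dehydrogenation of the enal, as for steroidal 4-en-3-ones, introduces the 5,6-alkene and delivers 17.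

**Step 7 (one-step CH3 to CHO oxidation on a homoannular diene).**
- Ways it can fail: hot stoichiometric SeO2 may hydroxylate C9, add to the diene, or stall at mixed oxidation levels.
- Fallback: it sets out from 16 and comes back at 17. The oxidation is split between two different oxidants.
  - Catalytic SeO2 with t-BuOOH at room temperature stops at 1β-[(E)-4-acetoxycinnamoyloxy]-12-hydroxydrima-5,7-dien-11-yl acetate F6.
  - Activated MnO2 then takes this dienylic alcohol selectively to the dienal.

**Step 9 (reductive epoxide opening).**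
- Ways it can fail: SmI2 may couple the enal, touch the cinnamate, or leave the alkene out of conjugation.
- Fallback: it sets out from 18 and comes back at 20.
  - The electron-transfer cleavage is replaced by palladium(0)-catalysed formate hydrogenolysis of the alkenyl oxirane (Pd2(dba)3, n-Bu3P, HCO2H–Et3N, dioxane).
  - This goes through a π-allyl palladium formate and delivers hydride to C6, giving the conjugated δ-hydroxy enal directly without any new isolated compound.

## Further compounds

F1 | step 6 | (2E,6E)-3,7,11-trimethyl-8-oxododeca-2,6,11-trien-1-yl acetate | CC(=C)CCC(=O)/C(C)=C/CC/C(C)=C/COC(C)=O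
F2 | step 6 | (2E,6E,8R)-8-hydroxy-3,7,11-trimethyldodeca-2,6,11-trien-1-yl acetate | CC(=C)CC[C@@H](O)/C(C)=C/CC/C(C)=C/COC(C)=O
F3 | step 6 | (2E,6E,8R)-8-[(E)-4-acetoxycinnamoyloxy]-3,7,11-trimethyldodeca-2,6,11-trien-1-yl acetate | CC(=C)CC[C@@H](OC(=O)/C=C/c1ccc(OC(C)=O)cc1)/C(C)=C/CC/C(C)=C/COC(C)=O
F4 | step 6 | 1β-[(E)-4-acetoxycinnamoyloxy]drim-7-en-11-yl acetate | CC1(C)CC[C@@H](OC(=O)/C=C/c2ccc(OC(C)=O)cc2)[C@]2(C)[C@@H](COC(C)=O)C(C)=CC[C@@H]12
F5 | step 6 | 1β-[(E)-4-acetoxycinnamoyloxy]-12-oxodrim-7-en-11-yl acetate | CC1(C)CC[C@@H](OC(=O)/C=C/c2ccc(OC(C)=O)cc2)[C@]2(C)[C@@H](COC(C)=O)C(C=O)=CC[C@@H]12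
F6 | step 7 | 1β-[(E)-4-acetoxycinnamoyloxy]-12-hydroxydrima-5,7-dien-11-yl acetate | CC1(C)CC[C@@H](OC(=O)/C=C/c2ccc(OC(C)=O)cc2)[C@]2(C)[C@@H](COC(C)=O)C(CO)=CC=C12
F0 | step 9 | none | none
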